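Late in Friday's run, target creeps from 42.2% of the substrate charged at 43 min to 51.2% at 81 min, and Wednesday's flask asks what that slow stretch means once target is already present.

| setting | Friday's | Thursday's | Tuesday's | Monday's | Wednesday's |
|---|---|---|---|---|---|
| substrate | 0.0500 M | 0.0200 M | 0.150 M | 0.0500 M | 0.0500 M |
| coupling partner | 0.0400 M | 0.0100 M | 0.0400 M | 0.120 M | 0.0400 M |
| target |  |  |  |  | 0.0150 M |
| time |  |  |  |  | 81 min |

| Friday's run: time / min | Friday's run: [target] / M | Thursday's run: time / min | Thursday's run: [target] / M | Tuesday's run: time / min | Tuesday's run: [target] / M | Monday's run: time / min | Monday's run: [target] / M |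
|---|---|---|---|---|---|---|---|
| 3.2 | 0.0029 | 3.2 | 2 × 10⁻⁴ | 3.2 | 0.0099 | 3.2 | 0.0094 |
| 6.2 | 0.0058 | 6.2 | 9 × 10⁻⁴ | 6.2 | 0.0165 | 6.2 | 0.0161 |
| 12 | 0.0100 | 12 | 0.0014 | 12 | 0.0253 | 12 | 0.0250 |
| 22 | 0.0151 | 22 | 0.0023 | 22 | 0.0310 | 22 | 0.0330 |
| 43 | 0.0211 | 43 | 0.0028 | 43 | 0.0334 | 43 | 0.0392 |
| 81 | 0.0256 | 81 | 0.0047 | 81 | 0.0333 | 81 | 0.0428 |

(each reading ± 3 × 10⁻⁴ M)

- reaction order in [substrate] at the outset, round the charge of the Friday's run, defined at two percent of the substrate turned into target (one fixed amount of target, the same in the runs compared)
- reaction order in [coupling partner] at the outset, round the charge of the Friday's run, defined at two percent of the substrate turned into target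
- target in the Wednesday's run at 81 min, as a share of the substrate charged

- Overall: substrate + coupling partner -> target.
- Constant volume, constant temperature.
- "The second partner" is coupling partner.
- An order is taken over about fifteen percent of the charge, up and down.
- A share of target counts the target that was charged too.

Take the rate as k times substrate times coupling partner, and let both fall one for one with target made. Then replace the drifting k by a single value, held from time zero, that lands on the last reading. Friday's run gives 0.376 /M/min, the mean constant of that run. The same reckoning stopped at 6.2 min reads 0.538 /M/min, so the mean lies below the early reading, and the dispute is over what that gap does in Wednesday's flask.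

Wednesday's flask has Friday's charges of substrate and coupling partner, plus target at 30.0% of the substrate. The forecast's maker reads the fade as a brake tied to target: “This looks like product-linked inhibition or catalyst loss, not simple reversibility”. The forecast gives orders of 1.1 and 1.1 and a share of 74%, and that share means a mean constant of 0.270 /M/min.

My own view is that target is a bystander and the coupling partner leaks away by another path. Tuesday's readings stop at 83.5% of the partner charged, the limiting reagent there, with 77.7% of the substrate not in target. On this view Wednesday keeps 0.376 /M/min, makes what Friday made, and ends at 81.2%.

The simulation gives orders of 1.0 and 1.0, and 86.4% for Wednesday's run. That stands 12 percentage points above the forecast and 5.2 points above my figure.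

    substrate + coupling partner → target (0.5412 /M/min)
    substrate + coupling partner → side product (0.09420 /M/min)
    2 coupling partner → lost reagent (0.2544 /M/min)
    substrate + coupling partner + target → 2 target (18.24 /M²/min)

Wednesday's result means a mean constant of 0.483 /M/min, which is above Friday's 0.376 /M/min, so the charged target raised the share, through the step in which target joins substrate and coupling partner. The same Wednesday's run with that step taken away ends at 72.5%, a mean constant of 0.252 /M/min. There the forecast's 0.270 /M/min would have stood close, and its share within 1.5 points.

All runs were generated by integration with made-up constants; the scatter is artificial.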